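**Assumption:** azulene numbering of ferutinin is used for every bicyclic compound (C3 carbinol, C3a/C8a ring fusion, C4 ester carbon, C6=C7 alkene). The (4R,5R) dioxaborolane in step 1 is assumed to show its usual facial sense on nerol; if not, its enantiomer is used.

**Retrosynthetic overview**
1. Ferutinin 22 ⇐ O-allyl ester 21 ⇐ jaeschkeanadiol 19 ⇐ β-hydroxy ketone 18 (C4=O) ⇐ 4-silyl dienol 15 ⇐ 4-silyl dienone 14 (the silyl group is the latent C4 oxygen).
2. Key disconnection of 14: C4–C5 and C3a–C8a are cut together, which opens both rings and leaves the monocyclic ynone 13. In 13 the C5 unit C5–C6(Me)=C7–C8–C8a is a cis-2-alkyl-1-isopropenylcyclopropane and the C2 unit C3a–C4 is a silyl ynone, joined by the chain C1–C2–C3.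
3. Enabling feature: in the seven-membered ring the trisubstituted C6=C7 alkene is homoallylic to the quaternary C8a, which is the pattern left by an opened vinylcyclopropane. C8a also carries the three-atom chain C1–C2–C3 that ends at C3a, so the cyclopentane closes in the same event as the cycloheptadiene.
4. 13 ⇐ nerol 1: Charette cyclopropanation sets C8a, the only stereocentre that enters the key step; CH2OH becomes isopropenyl and the prenyl terminus becomes the ynone. C3, C3a and C4 are then relayed from C8a.
5. Ring order: cyclopropane (temporary) → cyclopentane and cycloheptadiene together in step 9, with the cyclopropane consumed.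

Key step: step 9

**Step 1**
Reactants: 1 nerol
Product: 2 [(1S,2R)-2-methyl-2-(4-methylpent-3-en-1-yl)cyclopropyl]methanol
Conditions: Et2Zn, CH2I2 (forms Zn(CH2I)2), DME, (4R,5R)-2-butyl-N,N,N′,N′-tetramethyl-1,3,2-dioxaborolane-4,5-dicarboxamide (1.2 equiv), CH2Cl2, −10 °C → rt; aqueous work-up
Reagents that add atoms: diiodomethane, ICI
Why: Charette asymmetric Simmons–Smith cyclopropanation, in which the zinc alkoxide of the allylic alcohol binds the chiral dioxaborolane and directs Zn(CH2I)2 to one face of the 2,3-alkene only (the remote 6,7-alkene has no directing group), and the stereospecific syn addition turns the Z geometry of nerol into the cis relationship of CH2OH and side chain, so the ligand should set (1S,2R).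

**Step 2**
Reactants: 2 [(1S,2R)-2-methyl-2-(4-methylpent-3-en-1-yl)cyclopropyl]methanol
Product: 4 (1S,2R)-2-methyl-2-(4-methylpent-3-en-1-yl)cyclopropane-1-carboxylic acid, via aldehyde 3 (not isolated)
Conditions: TEMPO (20 mol %), PhI(OAc)2 (2.2 equiv), MeCN/H2O (1:1), rt
Reagents that add atoms: water, O
Why: TEMPO/PhI(OAc)2 oxoammonium oxidation of the primary alcohol through the aldehyde hydrate to the acid; no stereocentre is formed, and the trisubstituted alkene, the cyclopropane and the cyclopropyl α-C–H should be untouched under these near-neutral conditions.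

**Step 3**
Reactants: 4 (1S,2R)-2-methyl-2-(4-methylpent-3-en-1-yl)cyclopropane-1-carboxylic acid
Product: 5 1-[(1S,2R)-2-methyl-2-(4-methylpent-3-en-1-yl)cyclopropyl]ethan-1-one
Conditions: MeLi (3 equiv), Et2O, 0 °C → rt; then 1 M HCl, 0 °C
Reagents that add atoms: methyllithium, [Li]C
Why: Addition of MeLi to the lithium carboxylate gives a gem-dialkoxide that collapses to the methyl ketone only on work-up (classical acid-to-methyl-ketone conversion), so no tertiary alcohol forms and no stereocentre is touched.

**Step 4**
Reactants: 5 1-[(1S,2R)-2-methyl-2-(4-methylpent-3-en-1-yl)cyclopropyl]ethan-1-one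
Product: 7 3-[(1R,2S)-2-acetyl-1-methylcyclopropyl]propanal, via ozonide 6 (not isolated)
Conditions: O3, CH2Cl2, −78 °C; then PPh3, −78 °C → rt
Reagents that add atoms: ozone, O=[O+][O-]
Why: Ozonolysis (Criegee mechanism) of the only alkene with reductive cleavage of the ozonide by PPh3; the ketone and the cyclopropane are inert to ozone and no stereocentre is affected.

**Step 5**
Reactants: 8 ethynylmagnesium bromide; 9 benzyl(chloro)dimethylsilane
Product: 10 benzyl(ethynyl)dimethylsilane
Conditions: THF, 0 °C → rt
Reagents that add atoms: none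
Why: Nucleophilic substitution at silicon by the alkynyl Grignard reagent, the standard route to alkynylsilanes; the benzyl(dimethyl)silyl group is chosen because it can later be oxidised off an sp2 carbon.

**Step 6**
Reactants: 7 3-[(1R,2S)-2-acetyl-1-methylcyclopropyl]propanal; 10 benzyl(ethynyl)dimethylsilane
Product: 11 1-[(1S,2R)-2-{5-[benzyl(dimethyl)silyl]-3-hydroxypent-4-yn-1-yl}-2-methylcyclopropyl]ethan-1-one (both carbinol epimers)
Conditions: 10, n-BuLi, THF, −78 °C; then 7, −78 °C; sat. aq. NH4Cl
Reagents that add atoms: none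
Why: 1,2-Addition of a lithium acetylide to an aldehyde at −78 °C, which should be chemoselective over the less electrophilic, more hindered cyclopropyl methyl ketone; the new carbinol centre is formed without control and is erased in step 8.

**Step 7**
Reactants: 11 1-[(1S,2R)-2-{5-[benzyl(dimethyl)silyl]-3-hydroxypent-4-yn-1-yl}-2-methylcyclopropyl]ethan-1-one
Product: 12 1-[benzyl(dimethyl)silyl]-5-[(1R,2R)-1-methyl-2-(prop-1-en-2-yl)cyclopropyl]pent-1-yn-3-ol (both carbinol epimers)
Conditions: Ph3PCH3Br, NaN(SiMe3)2 (3 equiv each), THF, 0 → 40 °C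
Reagents that add atoms: methyltriphenylphosphonium bromide, C[P+](c1ccccc1)(c1ccccc1)c1ccccc1.[Br-]
Why: Wittig methylenation of the methyl ketone with excess non-stabilised ylide (the hydroxyl is carried as its alkoxide); the ketone enolises only toward CH3, so the cis cyclopropane should keep its configuration (the descriptor at the ring CH changes from S to R only because the priorities change).

**Step 8**
Reactants: 12 1-[benzyl(dimethyl)silyl]-5-[(1R,2R)-1-methyl-2-(prop-1-en-2-yl)cyclopropyl]pent-1-yn-3-ol
Product: 13 1-[benzyl(dimethyl)silyl]-5-[(1R,2R)-1-methyl-2-(prop-1-en-2-yl)cyclopropyl]pent-1-yn-3-one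
Conditions: Dess–Martin periodinane, CH2Cl2, 0 °C → rt
Reagents that add atoms: none
Why: Dess–Martin oxidation of the secondary propargylic alcohol to the ynone under non-basic conditions, which should spare the vinylcyclopropane and removes the uncontrolled carbinol centre.

**Step 9 (key step)**
Reactants: 13 1-[benzyl(dimethyl)silyl]-5-[(1R,2R)-1-methyl-2-(prop-1-en-2-yl)cyclopropyl]pent-1-yn-3-one
Product: 14 (8aR)-4-[benzyl(dimethyl)silyl]-6,8a-dimethyl-2,5,8,8a-tetrahydroazulen-3(1H)-one
Conditions: [Rh(CO)2Cl]2 (5 mol %), ClCH2CH2Cl (0.02 M), 70 °C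
Reagents that add atoms: none
Why: The monovalent rhodium catalyst binds the ynone alkyne and the isopropenyl group and inserts into the proximal cyclopropane bond (C7–C8a in product numbering), giving a trivalent rhodium σ-alkyl/π-allyl species; migratory insertion of the tethered alkyne into the Rh–C8a bond forms C3a–C8a and closes the cyclopentane (5-exo-dig carbometalation), and C(sp2)–C(allyl) reductive elimination at the allyl terminus forms C4–C5 and closes the cyclohepta-1,4-diene by contraction of the rhodacycle. The closest known reaction type is the rhodium-catalysed intramolecular [5+2] cycloaddition of vinylcyclopropanes with tethered alkynes, in the variant where the 2π partner is tethered to C2 of a cis-2-substituted vinylcyclopropane. The only stereocentre of the product, quaternary C8a, is transferred rather than created: the Rh–C bond replaces the cleaved ring bond and the new C–C bond replaces the Rh–C bond, both with retention, so the (R) centre set in step 1 should become C8a(R). The step needs proximal rather than distal ring cleavage and [5+2] rather than [3+2] closure; chelation by the tethered alkyne directs the metal to the ring bond that carries the tether, and the cis relationship of tether and isopropenyl group (from the Z geometry of nerol) should give the anti allyl unit that closes through its terminus. The position of the C6=C7 alkene follows from the allyl transposition, and the alkyne is electron-poor and flanked by an sp2 carbonyl carbon, which should ease insertion next to the quaternary centre.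

**Step 10**
Reactants: 14 (8aR)-4-[benzyl(dimethyl)silyl]-6,8a-dimethyl-2,5,8,8a-tetrahydroazulen-3(1H)-one
Product: 15 (3R,8aR)-4-[benzyl(dimethyl)silyl]-6,8a-dimethyl-3-(propan-2-yl)-1,2,3,5,8,8a-hexahydroazulen-3-ol
Conditions: i-PrMgCl, CeCl3 (anhydrous, pre-stirred), THF, −78 °C; sat. aq. NH4Cl
Reagents that add atoms: isopropylmagnesium chloride, CC(C)[Mg]Cl
Why: Organocerium 1,2-addition to the hindered, enolisable β-silyl enone (no conjugate addition, no enolisation expected); C3 is set by attack on the α face, anti to the angular methyl at C8a, which is expected to be pseudo-axial on the cyclopentenone while the ring CH2 at C8 lies nearer the enone plane, though the facial bias may be modest.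

**Step 11**
Reactants: 15 (3R,8aR)-4-[benzyl(dimethyl)silyl]-6,8a-dimethyl-3-(propan-2-yl)-1,2,3,5,8,8a-hexahydroazulen-3-ol
Product: 18 (3R,3aR,8aR)-3-hydroxy-6,8a-dimethyl-3-(propan-2-yl)-2,3,3a,5,8,8a-hexahydroazulen-4(1H)-one, via cyclic siloxane 16 (not isolated), via enol 17 (not isolated)
Conditions: n-Bu4NF, THF, 0 °C; then H2O2 (30% aq.), KHCO3, MeOH, rt
Reagents that add atoms: hydrogen peroxide, OO
Why: Tamao–Fleming-type oxidation of the benzyl(dimethyl)silyl alkenylsilane, in which fluoride-triggered loss of the benzyl group lets the C3 alkoxide close onto silicon (16), peroxide converts the C4–Si bond into the enol 17, and ketonisation sets C3a under the mildly basic, equilibrating conditions, where the trans-fused epimer (C4 carbonyl cis to and hydrogen-bonded with the C3 hydroxyl, trans to the isopropyl group) is expected to be favoured.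

**Step 12**
Reactants: 18 (3R,3aR,8aR)-3-hydroxy-6,8a-dimethyl-3-(propan-2-yl)-2,3,3a,5,8,8a-hexahydroazulen-4(1H)-one
Product: 19 jaeschkeanadiol
Conditions: Me4NBH(OAc)3, MeCN/AcOH (1:1), −30 → 0 °C
Reagents that add atoms: none
Why: Evans–Saksena hydroxyl-directed reduction, in which the C3 alkoxy(diacetoxy)borohydride delivers hydride intramolecularly to the face of the C4 carbonyl on which the C3 oxygen sits, so the 1,3-anti diol with the 4S (α) hydroxyl should form.

**Step 13**
Reactants: 19 jaeschkeanadiol; 20 4-(prop-2-en-1-yloxy)benzoic acid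
Product: 21 (3R,3aS,4S,8aR)-3-hydroxy-6,8a-dimethyl-3-(propan-2-yl)-1,2,3,3a,4,5,8,8a-octahydroazulen-4-yl 4-(prop-2-en-1-yloxy)benzoate
Conditions: DCC, DMAP (cat.), CH2Cl2, 0 °C → rt
Reagents that add atoms: none
Why: Steglich esterification, selective for the secondary C4 hydroxyl because the tertiary C3 hydroxyl is not acylated under these conditions; no stereocentre changes.

**Step 14**
Reactants: 21 (3R,3aS,4S,8aR)-3-hydroxy-6,8a-dimethyl-3-(propan-2-yl)-1,2,3,3a,4,5,8,8a-octahydroazulen-4-yl 4-(prop-2-en-1-yloxy)benzoate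
Product: 22 ferutinin
Conditions: Pd(PPh3)4 (5 mol %), morpholine, THF, rt
Reagents that add atoms: none
Why: Tsuji–Trost deallylation, in which zerovalent palladium ionises the allyl aryl ether to a π-allyl complex that morpholine traps; the homoallylic benzoate, the tertiary alcohol and the trisubstituted alkene are not substrates for this catalyst.

**Compound list**
1 | nerol, (2Z)-3,7-dimethylocta-2,6-dien-1-ol | CC(C)=CCC/C(C)=C\CO | starting material
2 | [(1S,2R)-2-methyl-2-(4-methylpent-3-en-1-yl)cyclopropyl]methanol | OC[C@H]1C[C@@]1(C)CCC=C(C)C | intermediate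
3 | (1S,2R)-2-methyl-2-(4-methylpent-3-en-1-yl)cyclopropane-1-carbaldehyde | O=C[C@H]1C[C@@]1(C)CCC=C(C)C | intermediate (not isolated)
4 | (1S,2R)-2-methyl-2-(4-methylpent-3-en-1-yl)cyclopropane-1-carboxylic acid | OC(=O)[C@H]1C[C@@]1(C)CCC=C(C)C | intermediate
5 | 1-[(1S,2R)-2-methyl-2-(4-methylpent-3-en-1-yl)cyclopropyl]ethan-1-one | CC(=O)[C@H]1C[C@@]1(C)CCC=C(C)C | intermediate
6 | ozonide of 5, 1-{(1S,2R)-2-[2-(5,5-dimethyl-1,2,4-trioxolan-3-yl)ethyl]-2-methylcyclopropyl}ethan-1-one | CC(=O)[C@H]1C[C@@]1(C)CCC2OOC(C)(C)O2 | intermediate (not isolated)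
7 | 3-[(1R,2S)-2-acetyl-1-methylcyclopropyl]propanal | CC(=O)[C@H]1C[C@@]1(C)CCC=O | intermediate
8 | ethynylmagnesium bromide | C#C[Mg]Br | starting material
9 | benzyl(chloro)dimethylsilane | C[Si](C)(Cl)Cc1ccccc1 | starting material
10 | benzyl(ethynyl)dimethylsilane | C#C[Si](C)(C)Cc1ccccc1 | intermediate
11 | 1-[(1S,2R)-2-{5-[benzyl(dimethyl)silyl]-3-hydroxypent-4-yn-1-yl}-2-methylcyclopropyl]ethan-1-one (both carbinol epimers) | CC(=O)[C@H]1C[C@@]1(C)CCC(O)C#C[Si](C)(C)Cc1ccccc1 | intermediate
12 | 1-[benzyl(dimethyl)silyl]-5-[(1R,2R)-1-methyl-2-(prop-1-en-2-yl)cyclopropyl]pent-1-yn-3-ol (both carbinol epimers) | C=C(C)[C@H]1C[C@@]1(C)CCC(O)C#C[Si](C)(C)Cc1ccccc1 | intermediate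
13 | 1-[benzyl(dimethyl)silyl]-5-[(1R,2R)-1-methyl-2-(prop-1-en-2-yl)cyclopropyl]pent-1-yn-3-one | C=C(C)[C@H]1C[C@@]1(C)CCC(=O)C#C[Si](C)(C)Cc1ccccc1 | intermediate
14 | (8aR)-4-[benzyl(dimethyl)silyl]-6,8a-dimethyl-2,5,8,8a-tetrahydroazulen-3(1H)-one | CC1=CC[C@@]2(C)CCC(=O)C2=C(C1)[Si](C)(C)Cc1ccccc1 | intermediate
15 | (3R,8aR)-4-[benzyl(dimethyl)silyl]-6,8a-dimethyl-3-(propan-2-yl)-1,2,3,5,8,8a-hexahydroazulen-3-ol | CC1=CC[C@@]2(C)CC[C@@](O)(C(C)C)C2=C(C1)[Si](C)(C)Cc1ccccc1 | intermediate
16 | cyclic siloxane of 15 (C3–O–SiMe2–C4 2,5-dihydro-1,2-oxasilole ring fused to the hydroazulene) | CC1=CC[C@@]2(C)CC[C@]3(C(C)C)O[Si](C)(C)C(C1)=C23 | intermediate (not isolated)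
17 | enol, (3R,8aR)-6,8a-dimethyl-3-(propan-2-yl)-1,2,3,5,8,8a-hexahydroazulene-3,4-diol | CC1=CC[C@@]2(C)CC[C@@](O)(C(C)C)C2=C(O)C1 | intermediate (not isolated)
18 | (3R,3aR,8aR)-3-hydroxy-6,8a-dimethyl-3-(propan-2-yl)-2,3,3a,5,8,8a-hexahydroazulen-4(1H)-one | CC1=CC[C@@]2(C)CC[C@@](O)(C(C)C)[C@@H]2C(=O)C1 | intermediate
19 | jaeschkeanadiol, (3R,3aS,4S,8aR)-6,8a-dimethyl-3-(propan-2-yl)-1,2,3,3a,4,5,8,8a-octahydroazulene-3,4-diol | CC1=CC[C@@]2(C)CC[C@@](O)(C(C)C)[C@@H]2[C@@H](O)C1 | intermediate
20 | 4-(prop-2-en-1-yloxy)benzoic acid | C=CCOc1ccc(cc1)C(O)=O | starting material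
21 | (3R,3aS,4S,8aR)-3-hydroxy-6,8a-dimethyl-3-(propan-2-yl)-1,2,3,3a,4,5,8,8a-octahydroazulen-4-yl 4-(prop-2-en-1-yloxy)benzoate | CC1=CC[C@@]2(C)CC[C@@](O)(C(C)C)[C@@H]2[C@@H](OC(=O)c2ccc(OCC=C)cc2)C1 | intermediate
22 | ferutinin, (3R,3aS,4S,8aR)-3-hydroxy-6,8a-dimethyl-3-(propan-2-yl)-1,2,3,3a,4,5,8,8a-octahydroazulen-4-yl 4-hydroxybenzoate | CC1=CC[C@@]2(C)CC[C@@](O)(C(C)C)[C@@H]2[C@@H](OC(=O)c2ccc(O)cc2)C1 | target

**Step count and risks**
Total steps: 14. Longest linear sequence: 13 (steps 1–4 and 6–14; step 5 is a one-step side branch).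

Steps most likely to fail:

Step 10. The organocerium reagent may attack both faces of the C3 carbonyl, because the angular methyl and the ring CH2 at C8 flank the planar enone from opposite sides and the bias toward the α face may be small. Fallback: the isopropyl group is introduced before the cycloaddition. Ynone 13 is treated with i-PrMgCl/CeCl3 at −78 °C to give the tertiary propargylic alcohol F2 as both C3 epimers. The mixture is cyclised under the conditions of step 9 to 15 and its C3 epimer F3, which are diastereomers on a rigid bicycle and are separated by chromatography. 15 re-enters the route at step 11; this costs the material that ends up as F3.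

Step 9. The π-allyl intermediate may close at its internal carbon (formal [3+2] product), the conjugated ynone may oligomerise on the metal, or the cis-alkyl vinylcyclopropane may undergo a thermal homo-1,5-hydrogen shift at 70 °C. Fallback: the cycloaddition is moved one oxidation level down. Propargylic alcohol 12 (a non-conjugated silylalkyne) is cyclised at room temperature with the cationic monovalent rhodium catalyst [Rh(C10H8)(cod)]SbF6 in ClCH2CH2Cl to the dienol F1 (both C3 epimers). F1 is oxidised with Dess–Martin periodinane to 14, where the route resumes.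

Step 11. The β-hydroxy ketone may undergo retro-aldol opening of the cyclopentane, or ketonise to the cis-fused C3a epimer, under the basic fluoride/peroxide conditions. Fallback: a non-basic unmasking of the alkenylsilane. 15 is epoxidised with VO(acac)2 (cat.) and t-BuOOH in CH2Cl2, a hydroxyl-directed reaction that should take only the C3a=C4 alkene, to give the epoxysilane F4. Dilute H2SO4 in aqueous THF then opens the epoxide at the silicon-bearing carbon and Peterson elimination of the silanol delivers the enol, which ketonises under acid to 18.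

**Further compounds**
F1 | step 9 | (8aR)-4-[benzyl(dimethyl)silyl]-6,8a-dimethyl-1,2,3,5,8,8a-hexahydroazulen-3-ol (both C3 epimers) | CC1=CC[C@@]2(C)CCC(O)C2=C(C1)[Si](C)(C)Cc1ccccc1
F2 | step 10 | 1-[benzyl(dimethyl)silyl]-4-methyl-3-{2-[(1R,2R)-1-methyl-2-(prop-1-en-2-yl)cyclopropyl]ethyl}pent-1-yn-3-ol (both C3 epimers) | C=C(C)[C@H]1C[C@@]1(C)CCC(O)(C(C)C)C#C[Si](C)(C)Cc1ccccc1
F3 | step 10 | (3S,8aR)-4-[benzyl(dimethyl)silyl]-6,8a-dimethyl-3-(propan-2-yl)-1,2,3,5,8,8a-hexahydroazulen-3-ol | CC1=CC[C@@]2(C)CC[C@](O)(C(C)C)C2=C(C1)[Si](C)(C)Cc1ccccc1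
F4 | step 11 | 3a,4-epoxide of 15 (oxirane oxygen syn to the C3 hydroxyl) | CC1=CC[C@@]2(C)CC[C@@](O)(C(C)C)[C@]23O[C@]3([Si](C)(C)Cc3ccccc3)C1
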